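**Retrosynthetic overview**
1. The two acids are carried as tert-butyl esters. The trienoate is cut at its C2=C3 bond (Horner–Wadsworth–Emmons, phosphonoacetate + sorbaldehyde) and at the C6–O ester bond.
2. Ring B is cut by a [4+2] disconnection at C7–C8 and C9–C10 (the quaternary carbon): a 2-silyloxydiene C10=C5–C6(OSi)=C7 on ring A plus di-tert-butyl acetylenedicarboxylate (C8≡C9 carrying C11 and C12).
3. Enabling feature: in ring B the C6 oxygen sits 1,3 to C8 and 1,4 to C9, the carboxyls are vicinal on C8/C9, and C10 is the fully substituted ring-fusion carbon. This is a cyclohexadiene retron with the enol ether at C5=C6 and the dienophile at C8/C9.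
4. C10, set in the cycloaddition, relays every other centre from the α face: C9 (kinetic protonation), C5 (protonation), C8 (hydrogenation), C6 (hydride).
5. Ring order: ring A comes with β-cyclocitral; ring B is the only ring built and the last one closed.

Key step: step 4

Numbering note: drimane numbering is used for positions (ring A = C1–C5, C10; ring B = C5–C10; C11 on C9, C12 on C8; β = the face of the C10 methyl group).
Assumption: the (S)-configured catalyst in step 4 is taken to give the (10S) adduct by analogy with fumarate dienophiles; if the opposite sense is found, the catalyst from (R)-α,α-diphenylprolinol is used and nothing else changes.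

**Step 1**
Reactants: 1 β-cyclocitral (2,6,6-trimethylcyclohex-1-ene-1-carbaldehyde)
Product: 2 (±)-1-(2,6,6-trimethylcyclohex-1-en-1-yl)ethan-1-ol
Conditions: MeMgBr, THF, 0 °C; then H2O
Reagents that add atoms: methylmagnesium bromide, C[Mg]Br
Why: Grignard 1,2-addition to the hindered enal (the β-carbon is fully substituted, so conjugate addition does not compete); the carbinol centre is racemic and is erased in step 2.

**Step 2**
Reactants: 2 (±)-1-(2,6,6-trimethylcyclohex-1-en-1-yl)ethan-1-ol
Product: 3 1-(2,6,6-trimethylcyclohex-1-en-1-yl)ethan-1-one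
Conditions: Dess–Martin periodinane, CH2Cl2, 0 °C to rt
Reagents that add atoms: none
Why: Dess–Martin oxidation of a secondary allylic alcohol to the methyl ketone; no stereocentre is present.

**Step 3**
Reactants: 3 1-(2,6,6-trimethylcyclohex-1-en-1-yl)ethan-1-one
Product: 4 triisopropyl{[1-(2,6,6-trimethylcyclohex-1-en-1-yl)ethenyl]oxy}silane
Conditions: i-Pr3SiOTf, Et3N, CH2Cl2, 0 °C to rt
Reagents that add atoms: triisopropylsilyl trifluoromethanesulfonate, CC(C)[Si](OS(=O)(=O)C(F)(F)F)(C(C)C)C(C)C
Why: Soft enolisation (silyl triflate/amine) can only remove a methyl proton, since the other α-carbon is the ring sp2 carbon and the twisted enone disfavours γ-deprotonation, so the cross-conjugated 2-silyloxydiene should form.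

**Step 4**
Reactants: 4 triisopropyl{[1-(2,6,6-trimethylcyclohex-1-en-1-yl)ethenyl]oxy}silane; 5 di-tert-butyl but-2-ynedioate
Product: 6 di-tert-butyl (8aS)-5,5,8a-trimethyl-4-[(triisopropylsilyl)oxy]-3,5,6,7,8,8a-hexahydronaphthalene-1,2-dicarboxylate (6-silyloxy-drima-5,8-diene-11,12-dioate with 10β-methyl)
Conditions: (S)-oxazaborolidinium triflimide [protonated (S)-3,3-diphenyl-1-(2-methylphenyl)tetrahydro-1H,3H-pyrrolo[1,2-c][1,3,2]oxazaborole, counter-ion (CF3SO2)2N−] (20 mol %), CH2Cl2, −78 to −40 °C
Reagents that add atoms: none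
Why: Proposed new method: an enantioselective [4+2] cycloaddition of a 2-silyloxydiene with an acetylenedicarboxylate under chiral oxazaborolidinium catalysis, whose closest known relatives are the oxazaborolidinium-catalysed Diels–Alder reactions of 2-silyloxydienes with fumarates and of acetylenic ketones with dienes, and the uncatalysed cycloaddition of 2,6,6-trimethyl-1-vinylcyclohexene with acetylenedicarboxylates. The boron Lewis acid binds one ester carbonyl of 5 and lowers its LUMO, the nucleophilic CH2 terminus (C7) of the silyl enol ether leads bond formation to C8 in an asynchronous normal-demand transition state, and C9 then bonds to the tetrasubstituted terminus C10, which is why a quaternary centre should form at low temperature. Ring B is closed intermolecularly as a six-membered ring by the two new bonds C7–C8 and C9–C10, suprafacially on the s-cis diene. The only stereocentre created is C10 and it is catalyst-controlled: the aryl group on boron and the gem-diphenyl unit shield one face of the bound alkynoate, so the diene can approach with only one of its enantiotopic faces while ring A points away from the catalyst. Regiochemistry and endo/exo selectivity do not arise because the dienophile is a C2-symmetric alkyne; the step needs periselectivity for [4+2] over [2+2] and enantiofacial selectivity, which the bulky triisopropylsilyl group (no silyl transfer, closure at C6 disfavoured) and the low temperature are meant to secure. The adduct already holds the C6 oxygen, both carboxyl carbons and the C8=C9 bond from which C9, C8, C5 and C6 are set by relay from C10.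

**Step 5**
Reactants: 6 di-tert-butyl (8aS)-5,5,8a-trimethyl-4-[(triisopropylsilyl)oxy]-3,5,6,7,8,8a-hexahydronaphthalene-1,2-dicarboxylate
Product: 9 di-tert-butyl (1R,4aS,8aS)-5,5,8a-trimethyl-4-oxo-1,4,4a,5,6,7,8,8a-octahydronaphthalene-1,2-dicarboxylate (6-oxo-drim-7-ene-11,12-dioate with 5α-H and 9α-H), via lithium trienolate 7 (not isolated), via silyl dienyl ether 8 (not isolated)
Conditions: LiN(i-Pr)2, THF, −78 °C; AcOH, −78 °C; then HF·pyridine, 0 °C
Reagents that add atoms: none
Why: γ-Deprotonation at C7 gives the extended ester enolate, whose kinetic α-protonation at C9 (deconjugative protonation of a dienolate, the known route from drim-8-ene to drim-7-ene diesters) should occur anti to the C10 methyl group and set the 9β-ester, and acid-mediated desilylation then protonates C5 anti to the same methyl group to give the trans-fused enone, which is also the thermodynamic ring fusion.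

**Step 6**
Reactants: 9 di-tert-butyl (1R,4aS,8aS)-5,5,8a-trimethyl-4-oxo-1,4,4a,5,6,7,8,8a-octahydronaphthalene-1,2-dicarboxylate
Product: 10 di-tert-butyl (1S,2S,4aS,8aS)-5,5,8a-trimethyl-4-oxodecahydronaphthalene-1,2-dicarboxylate (8β,9β-diester)
Conditions: H2 (3 atm), Pd/C (10 wt % Pd on carbon), EtOAc, rt
Reagents that add atoms: none
Why: Heterogeneous hydrogenation of the enone C7=C8 bond should deliver hydrogen from the α face, anti to the axial C10 methyl group, which places the C8 ester axial and cis to the C9 ester under neutral, non-epimerising conditions.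

**Step 7**
Reactants: 10 di-tert-butyl (1S,2S,4aS,8aS)-5,5,8a-trimethyl-4-oxodecahydronaphthalene-1,2-dicarboxylate
Product: 11 di-tert-butyl (1S,2S,4R,4aS,8aS)-4-hydroxy-5,5,8a-trimethyldecahydronaphthalene-1,2-dicarboxylate (6β-alcohol)
Conditions: NaBH4, MeOH/THF, 0 °C
Reagents that add atoms: none
Why: Borohydride reduction from the equatorial α direction, because the axial β trajectory at C6 is blocked by the syn-axial C10 methyl, C4 β-methyl and C8 ester groups (as with 6-oxo-5α-steroids), should give the axial 6β-alcohol while the tert-butyl esters are untouched.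

**Step 8**
Reactants: 11 di-tert-butyl (1S,2S,4R,4aS,8aS)-4-hydroxy-5,5,8a-trimethyldecahydronaphthalene-1,2-dicarboxylate; 12 2-(diethoxyphosphoryl)acetic acid
Product: 14 di-tert-butyl (1S,2S,4R,4aS,8aS)-4-{[2-(diethoxyphosphoryl)acetyl]oxy}-5,5,8a-trimethyldecahydronaphthalene-1,2-dicarboxylate, via phosphonoketene 13 (not isolated)
Conditions: DCC, DMAP (cat.), CH2Cl2, 0 °C to rt
Reagents that add atoms: none
Why: Carbodiimide activation of the phosphonoacetic acid (Steglich-type esterification) gives the phosphonoketene by elimination, a small and very electrophilic acyl donor known to esterify hindered alcohols, with retention at C6.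

**Step 9**
Reactants: 14 di-tert-butyl (1S,2S,4R,4aS,8aS)-4-{[2-(diethoxyphosphoryl)acetyl]oxy}-5,5,8a-trimethyldecahydronaphthalene-1,2-dicarboxylate; 15 (2E,4E)-hexa-2,4-dienal
Product: 16 di-tert-butyl (1S,2S,4R,4aS,8aS)-5,5,8a-trimethyl-4-{[(2E,4E,6E)-octa-2,4,6-trienoyl]oxy}decahydronaphthalene-1,2-dicarboxylate
Conditions: LiCl, DBU, MeCN, 0 °C to rt
Reagents that add atoms: none
Why: Horner–Wadsworth–Emmons olefination of a stabilised phosphonate under LiCl/amine conditions should form the new C2=C3 bond with E geometry (the 4E,6E geometry comes from the aldehyde), and the base is too weak to epimerise the C8 and C9 ester centres.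

**Step 10**
Reactants: 16 di-tert-butyl (1S,2S,4R,4aS,8aS)-5,5,8a-trimethyl-4-{[(2E,4E,6E)-octa-2,4,6-trienoyl]oxy}decahydronaphthalene-1,2-dicarboxylate
Product: 17 (1S,2S,4R,4aS,8aS)-5,5,8a-trimethyl-4-{[(2E,4E,6E)-octa-2,4,6-trienoyl]oxy}decahydronaphthalene-1,2-dicarboxylic acid (CNP0462207.1)
Conditions: CF3CO2H/CH2Cl2 (1:4), 0 °C to rt
Reagents that add atoms: none
Why: Acidolysis of both tert-butyl esters with loss of isobutene under anhydrous conditions should free the cis-diacid without touching the trienoate ester or any stereocentre.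

**Compound list**
1 | β-cyclocitral (2,6,6-trimethylcyclohex-1-ene-1-carbaldehyde) | CC1=C(C=O)C(C)(C)CCC1 | starting material
2 | (±)-1-(2,6,6-trimethylcyclohex-1-en-1-yl)ethan-1-ol (racemic) | CC(O)C1=C(C)CCCC1(C)C | intermediate
3 | 1-(2,6,6-trimethylcyclohex-1-en-1-yl)ethan-1-one | CC(=O)C1=C(C)CCCC1(C)C | intermediate
4 | triisopropyl{[1-(2,6,6-trimethylcyclohex-1-en-1-yl)ethenyl]oxy}silane | C=C(O[Si](C(C)C)(C(C)C)C(C)C)C1=C(C)CCCC1(C)C | intermediate
5 | di-tert-butyl but-2-ynedioate | CC(C)(C)OC(=O)C#CC(=O)OC(C)(C)C | starting material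
6 | di-tert-butyl (8aS)-5,5,8a-trimethyl-4-[(triisopropylsilyl)oxy]-3,5,6,7,8,8a-hexahydronaphthalene-1,2-dicarboxylate | CC(C)[Si](C(C)C)(C(C)C)OC1=C2C(C)(C)CCC[C@]2(C)C(C(=O)OC(C)(C)C)=C(C(=O)OC(C)(C)C)C1 | intermediate
7 | lithium trienolate of 6 (C7-deprotonated, drawn as the lithium enolate of the C11 ester; not isolated) | CC(C)[Si](C(C)C)(C(C)C)OC1=C2C(C)(C)CCC[C@]2(C)C(=C(O[Li])OC(C)(C)C)C(C(=O)OC(C)(C)C)=C1 | intermediate
8 | di-tert-butyl (1R,8aR)-5,5,8a-trimethyl-4-[(triisopropylsilyl)oxy]-1,5,6,7,8,8a-hexahydronaphthalene-1,2-dicarboxylate (9α-H; not isolated) | CC(C)[Si](C(C)C)(C(C)C)OC1=C2C(C)(C)CCC[C@]2(C)[C@@H](C(=O)OC(C)(C)C)C(C(=O)OC(C)(C)C)=C1 | intermediate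
9 | di-tert-butyl (1R,4aS,8aS)-5,5,8a-trimethyl-4-oxo-1,4,4a,5,6,7,8,8a-octahydronaphthalene-1,2-dicarboxylate | O=C1C=C(C(=O)OC(C)(C)C)[C@H](C(=O)OC(C)(C)C)[C@@]2(C)CCCC(C)(C)[C@H]12 | intermediate
10 | di-tert-butyl (1S,2S,4aS,8aS)-5,5,8a-trimethyl-4-oxodecahydronaphthalene-1,2-dicarboxylate | O=C1C[C@H](C(=O)OC(C)(C)C)[C@H](C(=O)OC(C)(C)C)[C@@]2(C)CCCC(C)(C)[C@H]12 | intermediate
11 | di-tert-butyl (1S,2S,4R,4aS,8aS)-4-hydroxy-5,5,8a-trimethyldecahydronaphthalene-1,2-dicarboxylate | O[C@@H]1C[C@H](C(=O)OC(C)(C)C)[C@H](C(=O)OC(C)(C)C)[C@@]2(C)CCCC(C)(C)[C@H]12 | intermediate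
12 | 2-(diethoxyphosphoryl)acetic acid | CCOP(=O)(OCC)CC(=O)O | starting material
13 | (diethoxyphosphoryl)ketene (not isolated) | CCOP(=O)(OCC)C=C=O | intermediate
14 | di-tert-butyl (1S,2S,4R,4aS,8aS)-4-{[2-(diethoxyphosphoryl)acetyl]oxy}-5,5,8a-trimethyldecahydronaphthalene-1,2-dicarboxylate | CCOP(=O)(OCC)CC(=O)O[C@@H]1C[C@H](C(=O)OC(C)(C)C)[C@H](C(=O)OC(C)(C)C)[C@@]2(C)CCCC(C)(C)[C@H]12 | intermediate
15 | (2E,4E)-hexa-2,4-dienal | C/C=C/C=C/C=O | starting material
16 | di-tert-butyl (1S,2S,4R,4aS,8aS)-5,5,8a-trimethyl-4-{[(2E,4E,6E)-octa-2,4,6-trienoyl]oxy}decahydronaphthalene-1,2-dicarboxylate | C/C=C/C=C/C=C/C(=O)O[C@@H]1C[C@H](C(=O)OC(C)(C)C)[C@H](C(=O)OC(C)(C)C)[C@@]2(C)CCCC(C)(C)[C@H]12 | intermediate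
17 | (1S,2S,4R,4aS,8aS)-5,5,8a-trimethyl-4-{[(2E,4E,6E)-octa-2,4,6-trienoyl]oxy}decahydronaphthalene-1,2-dicarboxylic acid | C/C=C/C=C/C=C/C(=O)O[C@@H]1C[C@H](C(=O)O)[C@H](C(=O)O)[C@@]2(C)CCCC(C)(C)[C@H]12 | target

**Step count and risks**
Total step count: 10. Longest linear sequence: 10 steps (from 1 to 17).

Steps most likely to fail:

Step 4 (Proposed new method). What may go wrong: insufficient enantiofacial discrimination at the fully substituted diene terminus, or diversion of the Lewis-acid pathway into [2+2] closure at the enol ether or silyl transfer to an open-chain adduct. The fallback uses known chemistry and sets out from 4 and 5. The uncatalysed thermal Diels–Alder reaction (toluene, 110 °C, sealed tube) is the established mode for 1-vinyl-2,6,6-trimethylcyclohexenes with acetylenedicarboxylates and should give the racemic adduct, that is 6 together with di-tert-butyl (8aR)-5,5,8a-trimethyl-4-[(triisopropylsilyl)oxy]-3,5,6,7,8,8a-hexahydronaphthalene-1,2-dicarboxylate F1. Preparative chromatography on a chiral stationary phase (amylose tris(3,5-dimethylphenylcarbamate)) separates the two, and the route is rejoined at 6.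

Step 5. What may go wrong: protonation of the trienolate at C7 or C5 in place of C9, or loss of the facial preference at C9 because ring B is almost flat while C5 is still trigonal. The fallback sets out from 6 and moves the deconjugation to a trans-decalin in which the C10 methyl group is truly axial (the classical drim-8-ene diester case). HF·pyridine (THF, 0 °C) should give the trans-fused β,γ-unsaturated ketone di-tert-butyl (4aS,8aS)-5,5,8a-trimethyl-4-oxo-3,4,4a,5,6,7,8,8a-octahydronaphthalene-1,2-dicarboxylate F2. NaBH4 (MeOH, 0 °C) should then give the 6β-alcohol di-tert-butyl (4R,4aS,8aS)-4-hydroxy-5,5,8a-trimethyl-3,4,4a,5,6,7,8,8a-octahydronaphthalene-1,2-dicarboxylate F3. Deconjugation (LiN(i-Pr)2, 2.2 equiv, THF, −78 °C; then AcOH) should give the 7-ene 9β-ester di-tert-butyl (1R,4R,4aS,8aS)-4-hydroxy-5,5,8a-trimethyl-1,4,4a,5,6,7,8,8a-octahydronaphthalene-1,2-dicarboxylate F4. Hydrogenation from the α face (H2, Pd/C, EtOAc) then returns to the route at 11.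

Step 8. What may go wrong: slow acyl transfer to the axial C6 hydroxyl group, which has three syn-axial neighbours, and competing attack of this hydroxyl group on the axial C12 ester (lactonisation with loss of tert-butanol). The fallback sets out from 11 and builds the phosphonoacetate in the reverse order. Acylation with bromoacetyl bromide (pyridine, CH2Cl2, −20 °C), the smallest and most electrophilic two-carbon acyl donor, should give di-tert-butyl (1S,2S,4R,4aS,8aS)-4-(2-bromoacetoxy)-5,5,8a-trimethyldecahydronaphthalene-1,2-dicarboxylate F5. A Michaelis–Arbuzov reaction with P(OEt)3 (neat, 110 °C) then forms the C–P bond and returns to the route at 14.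

**Further compounds**
F1 | step 4 | di-tert-butyl (8aR)-5,5,8a-trimethyl-4-[(triisopropylsilyl)oxy]-3,5,6,7,8,8a-hexahydronaphthalene-1,2-dicarboxylate (enantiomer of 6) | CC(C)[Si](C(C)C)(C(C)C)OC1=C2C(C)(C)CCC[C@@]2(C)C(C(=O)OC(C)(C)C)=C(C(=O)OC(C)(C)C)C1
F2 | step 5 | di-tert-butyl (4aS,8aS)-5,5,8a-trimethyl-4-oxo-3,4,4a,5,6,7,8,8a-octahydronaphthalene-1,2-dicarboxylate | O=C1CC(C(=O)OC(C)(C)C)=C(C(=O)OC(C)(C)C)[C@@]2(C)CCCC(C)(C)[C@H]12
F3 | step 5 | di-tert-butyl (4R,4aS,8aS)-4-hydroxy-5,5,8a-trimethyl-3,4,4a,5,6,7,8,8a-octahydronaphthalene-1,2-dicarboxylate | O[C@@H]1CC(C(=O)OC(C)(C)C)=C(C(=O)OC(C)(C)C)[C@@]2(C)CCCC(C)(C)[C@H]12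
F4 | step 5 | di-tert-butyl (1R,4R,4aS,8aS)-4-hydroxy-5,5,8a-trimethyl-1,4,4a,5,6,7,8,8a-octahydronaphthalene-1,2-dicarboxylate | O[C@@H]1C=C(C(=O)OC(C)(C)C)[C@H](C(=O)OC(C)(C)C)[C@@]2(C)CCCC(C)(C)[C@H]12
F5 | step 8 | di-tert-butyl (1S,2S,4R,4aS,8aS)-4-(2-bromoacetoxy)-5,5,8a-trimethyldecahydronaphthalene-1,2-dicarboxylate | BrCC(=O)O[C@@H]1C[C@H](C(=O)OC(C)(C)C)[C@H](C(=O)OC(C)(C)C)[C@@]2(C)CCCC(C)(C)[C@H]12
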